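## Structural features

The target 13 is a 2,3-dihydrobenzofuran: benzo ring A is fused to the oxygen ring B (O1, C2, C3, C3a, C7a). C2 carries a 3,4,5-trimethoxyphenyl group, C3 a hydroxymethyl arm (C9), and C5 of ring A, para to O1, an (E)-3-hydroxyprop-1-enyl chain. C2 and C3 are adjacent stereocentres, (2R,3S), with the aryl group and the CH2OH arm trans; both are benzylic and C2 is also an aryl ether carbon. Fragile points are the C2–O1 benzylic ether (acid, hydrogenolysis), the cinnamyl alcohol (acid, oxidants) and the electron-rich trimethoxyarene (oxidants). Any intermediate with a carbonyl carbon on C3 is also fragile, because it is a β-aryloxy carbonyl compound that can epimerise and open ring B by E1cB. The side chain is routine; the real difficulty is absolute and relative control at two contiguous benzylic centres that bear two different carbon groups. The feature exploited is that C2–C3 is the former C2=C3 bond of a benzofuran, and that aryl on C2 trans to a carbon arm on C3 is the result of anti addition of two carbon groups across it. In the route the descriptor at C3 changes from R (compounds 6 to 9) to S (10, 12, 13) without any inversion, because only CH2OH ranks between C2 and the ring carbon C3a.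

## Logic of the disconnections

13 to 12, and 12 to 10 plus 11. The allylic alcohol is taken back to the ester 12, and the C5–vinyl bond is cut. The three-carbon chain is the most sensitive part of 13 and is best put on last. The gain is that 10 is a plain aryl bromide that already holds both stereocentres. The demand is that the coupling and the hydride reduction tolerate a free hydroxyl group and a benzylic ether, and that the C5 bromine survives everything before it.

10 to 8 (through 9), and 8 to 7. The one-carbon arm C9 is traced back to a propenyl and then an allyl group, so the C9=C10 bond is the one cleaved in the forward direction. The reason is that the C3 arm must come from a carbon electrophile that a chiral catalyst can deliver, and allyl is the smallest such group. The gain is that 7 is the key-step product minus boron. The demand is that trimming must not move the double bond past C9 into the benzylic C3–H, and that 9 is reduced before base can open ring B.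

7 to 6. The C2–H bond is replaced by C2–B. Boron is the atom that brings the aryl group to C2, so it has to be there in the preceding compound. The gain is that 6 is a direct three-component adduct. The demand is protodeboronation with retention, since hydrogen must end cis to the allyl group.

6 to 5 plus 3. The C3–C9 bond and the C2–aryl bond are cut together. These are the two bonds to the stereocentres, and they form on opposite faces in one event. The gain is the largest of the route: two stereocentres and two C–C bonds are exchanged for a flat heteroaryl boronate and 3. The demands are facial control at C3 by a chiral ligand on the electrophile, strictly anti migration, and a palladium catalyst that ionises 3 but does not insert into the C5–Br bond.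

5 to 4 plus 2, and 4 to 1. The B–C2 bond and then the C2–Li bond are cut, which leaves two commercial materials. The bromine at C5 is kept as the spectator because it is para to oxygen and so slow to add to zerovalent palladium at room temperature, yet reactive enough for the later coupling at 100 °C. The demand is a base that removes C2–H without exchanging the bromine, hence a lithium amide at −78 °C and not an alkyllithium.

## Other disconnections considered

Alternative 1: The cut removes ring A (C3a–C7a, C4–C5, C6–C7), which also opens ring B. In the forward direction the tethered diyne A2 would be co-cyclised with the terminal alkyne of enyne A3 under Cp*RuCl(cod) to give A1. A2 carries a triisopropylsilyl-capped ynol ether on the C2 oxygen and an ethynyl group on C3; the ruthenacycle formed from its two alkynes takes up the third alkyne.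
- In favour: both stereocentres would be made beforehand on an open chain by established acyclic stereocontrol and are spectators in the key step. The C5 chain arrives complete, with its E geometry and oxidation level. No aryl halide meets palladium. On these three points the alternative is the better plan.
- Against: A2 needs its own enantioselective synthesis of several steps. Its ynol ether has a hydrogen on C3 and is therefore open to thermal retro-ene loss of a ketene, and to hydrolysis. Placement of the A3 substituent at C5 and not C6 rests only on the steric bias of the silyl cap. The alkene of A3 can compete as a 2π partner. The C7 silyl group of A1 must later be removed with protic acid or hot fluoride, which the benzylic ether and the allylic alcohol tolerate poorly.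
- Comparison: on structure the alternative is more convergent but leaves an extra silicon to erase. On mechanism its key step follows a well-known metallacycle pathway and creates no stereocentre, so it is the more predictable (equal or better there); the chosen step achieves more, but is unprecedented. On step economy the chosen plan is clearly shorter, since A1 still needs two deprotections after a precursor synthesis longer than the whole chosen route.

Alternative 2: The cut is at O1–C2 and C3–C9 of the aromatic benzofuran A4, and the stereocentres are added afterwards by reduction of C2=C3. In the forward direction the alkynylphenol A5 would undergo 5-endo oxypalladation under PdI2/KI, the C3–palladium bond would insert CO, and methanolysis would release A4, with air as terminal oxidant.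
- In favour: A5 is one Sonogashira coupling from commercial materials, and the carbonylative heterocyclisation is well established. C9 arrives as a single carbon, so nothing has to be trimmed. Divalent palladium leaves the C5 bromide alone. For assembling the skeleton this alternative is the better plan.
- Against: every stereochemical problem is postponed to hydrogenation of a tetrasubstituted, aromatic C2=C3 bond, for which enantioselective catalysts are not dependable. Syn delivery of hydrogen would give the cis relationship, so C3 would have to be epimerised through the ester enolate. That enolate can expel the phenoxide O1 (retro-oxa-Michael), which would erase C2 as well. The C–Br bond is also at risk under hydrogenation.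
- Comparison: on structure the alternative maps better onto the C3 arm and worse onto the stereocentres. On mechanism it separates a robust bond construction from a weak stereo-defining step, whereas the chosen plan sets the relative configuration by the anti geometry of one event. On step economy the two are about equal: two steps to A4, then reduction, epimerisation, ester reduction and the same two side-chain steps.

Alternative 3: Ring A is cut at C3a–C4 and C5–C6 and built by cycloaddition onto an intact, stereodefined ring B. In the forward direction diene A7 (C3a=C7a of the dihydrofuran plus the vinyl group C7=C6) would be made from lactone A9 through an enol derivative and a vinyl coupling. It would add methyl propiolate A8 in a Diels–Alder reaction, and DDQ in the same flask would dehydrogenate the cyclohexadiene to A6.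
- In favour: the stereocentres come from a lactone that is accessible by established asymmetric chemistry, and they are not touched. The regiochemistry is the normal "para" one: the oxygen on C7a makes C3a the nucleophilic terminus, which bonds to the unsubstituted alkyne carbon and so places the ester on C5. The C3 arm already has its final length. On stereochemical security and on the C3 arm this alternative is the better plan.
- Against: A7 is a 2-oxygenated diene, a hydrolytically labile cyclic enol ether that has to be made from a sensitive lactone enol derivative. DDQ can also abstract hydride from C2–H of A6 (benzylic, ether, para-methoxyaryl) and aromatise ring B, with loss of both stereocentres. A6 still lacks two carbons of the chain, so reduction, olefination, reduction and desilylation would follow.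
- Comparison: on structure both plans keep ring B and differ in whether ring A or the C2/C3 substituents are added. On mechanism the cycloaddition is the more predictable and its regiochemistry is intrinsically secured (equal or better), but its oxidant clashes with its own product. On step economy the alternative is roughly twice as long once A9 is counted.

Key step: step 1

Assumption: the sense of induction of the bisphosphine in the allylation of this oxygen heterocycle cannot be derived with confidence, so the route is written with the BINAP enantiomer that delivers the drawn configuration, to be identified from the first run.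

Step 1
Reactants: 1 5-bromo-1-benzofuran; 2 4,4,5,5-tetramethyl-2-(3,4,5-trimethoxyphenyl)-1,3,2-dioxaborolane; 3 allyl acetate
Product: 6 2-[(2R,3R)-3-allyl-5-bromo-2-(3,4,5-trimethoxyphenyl)-2,3-dihydro-1-benzofuran-2-yl]-4,4,5,5-tetramethyl-1,3,2-dioxaborolane, via 5-bromo-2-lithio-1-benzofuran 4 (not isolated), via lithium boron ate complex 5 (not isolated)
Conditions: LiN(iPr)2 (1.05 equiv), THF, −78 °C; then 2, −78 °C → rt; volatiles removed in vacuo; then Pd2(dba)3 (2.5 mol %), BINAP (6 mol %, enantiomer giving the (2R,3R) product), 3 (1.5 equiv), THF, 0 °C → rt
Reagents that add atoms: none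
Why: Proposed new method: the amide base removes the C2–H next to oxygen (an alkyllithium would exchange the bromine) to give 4, which adds to the boron of 2 to form 5; zerovalent palladium with BINAP ionises 3 to a cationic π-allylpalladium complex, which is attacked outer-sphere by the enol-ether-like C3 of 5, and this C3–C9 bond formation is coupled to an antiperiplanar 1,2-shift of the trimethoxyphenyl group from boron to C2. The closest known reaction types are the enantioselective palladium-catalysed allylation with 1,2-boronate migration of indol-2-yl boron ate complexes and the electrophile-induced migrations of furan-2-yl ate complexes; the benzofuran is less nucleophilic at C3 than an indole, which is why the step is a proposal. No ring is closed, because ring B is already present in 1. The C3 stereocentre is set by the chiral bisphosphine on the allylpalladium electrophile, which selects one enantiotopic face of C3; the C2 stereocentre follows from it, because the aryl group must enter on the face opposite the incoming allyl group, so aryl and allyl end trans and boron cis to allyl. The step needs chemoselectivity for ionisation of 3 over insertion into the C5–Br bond, which the electron-rich, para-oxygenated bromoarene and the low temperature should secure. It also needs C3 attack to win over transfer of the heteroaryl group to palladium, which the tetracoordinate pinacol boronate and the electron-rich migrating group favour; removing diisopropylamine with the solvent keeps it from consuming the allyl electrophile.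

Step 2
Reactants: 6 2-[(2R,3R)-3-allyl-5-bromo-2-(3,4,5-trimethoxyphenyl)-2,3-dihydro-1-benzofuran-2-yl]-4,4,5,5-tetramethyl-1,3,2-dioxaborolane
Product: 7 (2R,3R)-3-allyl-5-bromo-2-(3,4,5-trimethoxyphenyl)-2,3-dihydro-1-benzofuran
Conditions: Bu4NF·3H2O (1.5 equiv), toluene, 45 °C
Reagents that add atoms: none
Why: Fluoride-promoted protodeboronation of a tertiary benzylic pinacol boronate: fluoride adds to boron and water bound to the ate complex delivers the proton to C2 from the side of the departing boron, so the configuration is retained. Hydrogen therefore ends cis to the allyl group and the aryl group stays trans to it.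

Step 3
Reactants: 7 (2R,3R)-3-allyl-5-bromo-2-(3,4,5-trimethoxyphenyl)-2,3-dihydro-1-benzofuran
Product: 8 (2R,3R)-5-bromo-3-[(E)-prop-1-en-1-yl]-2-(3,4,5-trimethoxyphenyl)-2,3-dihydro-1-benzofuran
Conditions: [Ir(cod)(PMePh2)2]PF6 (2 mol %, activated with H2, then degassed), THF, rt
Reagents that add atoms: none
Why: Metal-hydride alkene isomerisation: the cationic iridium hydride moves the terminal double bond by one position and should stop at the disubstituted (E)-propenyl stage, without inserting into C–Br and under neutral conditions that leave C2 and C3 alone. The alkene geometry is immaterial because the bond is cleaved next.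

Step 4
Reactants: 8 (2R,3R)-5-bromo-3-[(E)-prop-1-en-1-yl]-2-(3,4,5-trimethoxyphenyl)-2,3-dihydro-1-benzofuran
Product: 10 [(2R,3S)-5-bromo-2-(3,4,5-trimethoxyphenyl)-2,3-dihydro-1-benzofuran-3-yl]methanol, via 3-carbaldehyde 9 (not isolated)
Conditions: O3, CH2Cl2/MeOH, −78 °C (to the end point only); then NaBH4, −78 °C → 0 °C
Reagents that add atoms: ozone, [O-][O+]=O
Why: Ozonolysis with reductive work-up: the electron-rich disubstituted alkene should be consumed much faster than the trimethoxyarene, and hydride added cold to the same flask turns the peroxidic intermediates and aldehyde 9 directly into the primary alcohol. The epimerisable β-aryloxy aldehyde is thus never held under base at room temperature, and neither stereocentre is touched.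

Step 5
Reactants: 10 [(2R,3S)-5-bromo-2-(3,4,5-trimethoxyphenyl)-2,3-dihydro-1-benzofuran-3-yl]methanol; 11 methyl acrylate
Product: 12 methyl (2E)-3-[(2R,3S)-3-(hydroxymethyl)-2-(3,4,5-trimethoxyphenyl)-2,3-dihydro-1-benzofuran-5-yl]prop-2-enoate
Conditions: Pd(OAc)2 (5 mol %), P(o-tol)3 (10 mol %), Et3N, DMF, 100 °C
Reagents that add atoms: none
Why: Mizoroki–Heck reaction: oxidative addition of the aryl bromide, syn insertion of 11 and syn β-hydride elimination should give the (E)-cinnamate. The free primary alcohol and the benzylic ether are inert to the amine base.

Step 6
Reactants: 12 methyl (2E)-3-[(2R,3S)-3-(hydroxymethyl)-2-(3,4,5-trimethoxyphenyl)-2,3-dihydro-1-benzofuran-5-yl]prop-2-enoate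
Product: 13 (2E)-3-[(2R,3S)-3-(hydroxymethyl)-2-(3,4,5-trimethoxyphenyl)-2,3-dihydro-1-benzofuran-5-yl]prop-2-en-1-ol
Conditions: iBu2AlH (4 equiv), CH2Cl2, −78 °C → −20 °C; aqueous potassium sodium tartrate
Reagents that add atoms: none
Why: 1,2-Reduction of a conjugated ester by a dialkylaluminium hydride gives the allylic alcohol with the E geometry intact; the extra equivalents cover the free hydroxyl group. The neutral tartrate work-up spares the cinnamyl alcohol and the benzylic ether.

## Compound list

1 | 5-bromo-1-benzofuran | Brc1ccc2occc2c1 | starting material
2 | 4,4,5,5-tetramethyl-2-(3,4,5-trimethoxyphenyl)-1,3,2-dioxaborolane | COc1cc(B2OC(C)(C)C(C)(C)O2)cc(OC)c1OC | starting material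
3 | allyl acetate (prop-2-en-1-yl acetate) | C=CCOC(C)=O | starting material
4 | 5-bromo-2-lithio-1-benzofuran | [Li]c1cc2cc(Br)ccc2o1 | intermediate (not isolated)
5 | lithium (5-bromo-1-benzofuran-2-yl)(pinacolato)(3,4,5-trimethoxyphenyl)borate | [Li+].COc1cc([B-]2(c3cc4cc(Br)ccc4o3)OC(C)(C)C(C)(C)O2)cc(OC)c1OC | intermediate (not isolated)
6 | 2-[(2R,3R)-3-allyl-5-bromo-2-(3,4,5-trimethoxyphenyl)-2,3-dihydro-1-benzofuran-2-yl]-4,4,5,5-tetramethyl-1,3,2-dioxaborolane (aryl and allyl trans, boron cis to allyl) | COc1cc([C@]2(B3OC(C)(C)C(C)(C)O3)Oc3ccc(Br)cc3[C@H]2CC=C)cc(OC)c1OC | intermediate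
7 | (2R,3R)-3-allyl-5-bromo-2-(3,4,5-trimethoxyphenyl)-2,3-dihydro-1-benzofuran (trans) | COc1cc([C@@H]2Oc3ccc(Br)cc3[C@H]2CC=C)cc(OC)c1OC | intermediate
8 | (2R,3R)-5-bromo-3-[(E)-prop-1-en-1-yl]-2-(3,4,5-trimethoxyphenyl)-2,3-dihydro-1-benzofuran (trans) | COc1cc([C@@H]2Oc3ccc(Br)cc3[C@H]2/C=C/C)cc(OC)c1OC | intermediate
9 | (2R,3R)-5-bromo-2-(3,4,5-trimethoxyphenyl)-2,3-dihydro-1-benzofuran-3-carbaldehyde (trans) | COc1cc([C@@H]2Oc3ccc(Br)cc3[C@H]2C=O)cc(OC)c1OC | intermediate (not isolated)
10 | [(2R,3S)-5-bromo-2-(3,4,5-trimethoxyphenyl)-2,3-dihydro-1-benzofuran-3-yl]methanol (trans) | COc1cc([C@@H]2Oc3ccc(Br)cc3[C@H]2CO)cc(OC)c1OC | intermediate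
11 | methyl acrylate | C=CC(=O)OC | starting material
12 | methyl (2E)-3-[(2R,3S)-3-(hydroxymethyl)-2-(3,4,5-trimethoxyphenyl)-2,3-dihydro-1-benzofuran-5-yl]prop-2-enoate | COc1cc([C@@H]2Oc3ccc(/C=C/C(=O)OC)cc3[C@H]2CO)cc(OC)c1OC | intermediate
13 | (2E)-3-[(2R,3S)-3-(hydroxymethyl)-2-(3,4,5-trimethoxyphenyl)-2,3-dihydro-1-benzofuran-5-yl]prop-2-en-1-ol | COc1cc([C@@H]2Oc3ccc(/C=C/CO)cc3[C@H]2CO)cc(OC)c1OC | target

## Step count and least certain steps

Total step count: 6. Longest linear sequence: 6 steps, from 1 to 13.

Step 1 (key step, proposed new method). The attack of the benzofuran C3 on the allylpalladium cation may be too slow, because the oxygen heterocycle donates less than an indole. Transfer of the heteroaryl group from boron to palladium (allylation at C2) or insertion of zerovalent palladium into the C5–Br bond could then take over. Enantiofacial discrimination may also be weak, since the chiral ligand sits far from C3.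

Fallback for step 1 (known chemistry): it sets out from 4 and comes back to the route at 10, replacing steps 1 to 4. 4, made as in step 1, is quenched with B(OiPr)3 and the crude boronate is oxidised with H2O2 to 5-bromo-1-benzofuran-2(3H)-one F1. Acid-catalysed methanolysis opens the lactone to methyl (5-bromo-2-hydroxyphenyl)acetate F2. The phenol is alkylated with 3,4,5-trimethoxybenzyl chloride (K2CO3, DMF) to methyl {5-bromo-2-[(3,4,5-trimethoxybenzyl)oxy]phenyl}acetate F3. Diazo transfer with 4-acetamidobenzenesulfonyl azide and DBU gives methyl {5-bromo-2-[(3,4,5-trimethoxybenzyl)oxy]phenyl}(diazo)acetate F4. A chiral dirhodium tetracarboxylate such as Rh2(S-PTTL)4, or its mirror image, whichever leads to 2R, then effects enantioselective intramolecular carbenoid insertion into the benzylic ether C–H. This closes ring B as methyl (2R,3S)-5-bromo-2-(3,4,5-trimethoxyphenyl)-2,3-dihydro-1-benzofuran-3-carboxylate F5 (cis). Brief equilibration at C3 with NaOMe in MeOH gives methyl (2R,3R)-5-bromo-2-(3,4,5-trimethoxyphenyl)-2,3-dihydro-1-benzofuran-3-carboxylate F6 (trans), and LiBH4 reduces it to 10.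

Step 2. Protonation could proceed through a free α-oxygenated benzylic carbanion instead of the retentive front-side pathway. The proton would then arrive anti to the allyl group and the trans relationship would be lost. Fluoride activation of the hindered tertiary boronate could also be slow.

Fallback for step 2: it sets out from 6 and comes back at 7. NaBO3·4H2O in THF/water at 0 °C oxidises the C–B bond, and the hemiketal opens to (2R)-2-(5-bromo-2-hydroxyphenyl)-1-(3,4,5-trimethoxyphenyl)pent-4-en-1-one F7. This is reduced in the same flask with NaBH4 to (2R)-2-(5-bromo-2-hydroxyphenyl)-1-(3,4,5-trimethoxyphenyl)pent-4-en-1-ol F8; either configuration at C1 serves. Catalytic TsOH in CH2Cl2 then ionises the benzylic alcohol, and the phenol closes on the para-methoxy-stabilised cation anti to the allyl group to give 7. The weak point of this detour is enolisation of F7 at the former C3; it is limited by keeping the oxidation cold and reducing at once.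

Step 3. The double bond could migrate past the propenyl stage through the benzylic C3–H into conjugation with ring A. That would scramble or destroy the C3 stereocentre and could end in aromatisation of ring B.

Fallback for step 3: it sets out from 7 and comes back at 10, so it also replaces step 4. Tsuji–Wacker oxidation (PdCl2, CuCl, O2, DMF/water; divalent palladium does not insert into C–Br) gives 1-[(2R,3R)-5-bromo-2-(3,4,5-trimethoxyphenyl)-2,3-dihydro-1-benzofuran-3-yl]propan-2-one F9. Baeyer–Villiger oxidation with mCPBA (NaHCO3 buffer), in which the primary alkyl group migrates in preference to methyl, gives [(2R,3S)-5-bromo-2-(3,4,5-trimethoxyphenyl)-2,3-dihydro-1-benzofuran-3-yl]methyl acetate F10. K2CO3 in MeOH then releases 10.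

Step 4. Ozone could over-oxidise the electron-rich trimethoxyarene if it is dosed past the end point. At the aldehyde stage, base-triggered opening of ring B or epimerisation at C3 could occur before the hydride arrives.

Fallback for step 4: it sets out from 8 and comes back at 10. Catalytic dihydroxylation (K2OsO4·2H2O, N-methylmorpholine N-oxide, acetone/water) gives 1-[(2R,3S)-5-bromo-2-(3,4,5-trimethoxyphenyl)-2,3-dihydro-1-benzofuran-3-yl]propane-1,2-diol F11, a mixture at the two diol carbons. NaIO4 on silica in CH2Cl2 cleaves it under neutral conditions to 9, which is filtered directly into NaBH4/MeOH at 0 °C to give 10.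

## Further compounds

F1 | step 1 | 5-bromo-1-benzofuran-2(3H)-one | O=C1Cc2cc(Br)ccc2O1
F2 | step 1 | methyl (5-bromo-2-hydroxyphenyl)acetate | COC(=O)Cc1cc(Br)ccc1O
F3 | step 1 | methyl {5-bromo-2-[(3,4,5-trimethoxybenzyl)oxy]phenyl}acetate | COC(=O)Cc1cc(Br)ccc1OCc1cc(OC)c(OC)c(OC)c1
F4 | step 1 | methyl {5-bromo-2-[(3,4,5-trimethoxybenzyl)oxy]phenyl}(diazo)acetate | COC(=O)C(=[N+]=[N-])c1cc(Br)ccc1OCc1cc(OC)c(OC)c(OC)c1
F5 | step 1 | methyl (2R,3S)-5-bromo-2-(3,4,5-trimethoxyphenyl)-2,3-dihydro-1-benzofuran-3-carboxylate (cis) | COc1cc([C@@H]2Oc3ccc(Br)cc3[C@@H]2C(=O)OC)cc(OC)c1OC
F6 | step 1 | methyl (2R,3R)-5-bromo-2-(3,4,5-trimethoxyphenyl)-2,3-dihydro-1-benzofuran-3-carboxylate (trans) | COc1cc([C@@H]2Oc3ccc(Br)cc3[C@H]2C(=O)OC)cc(OC)c1OC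
F7 | step 2 | (2R)-2-(5-bromo-2-hydroxyphenyl)-1-(3,4,5-trimethoxyphenyl)pent-4-en-1-one | COc1cc(C(=O)[C@H](CC=C)c2cc(Br)ccc2O)cc(OC)c1OC
F8 | step 2 | (2R)-2-(5-bromo-2-hydroxyphenyl)-1-(3,4,5-trimethoxyphenyl)pent-4-en-1-ol (both C1 epimers) | COc1cc(C(O)[C@H](CC=C)c2cc(Br)ccc2O)cc(OC)c1OC
F9 | step 3 | 1-[(2R,3R)-5-bromo-2-(3,4,5-trimethoxyphenyl)-2,3-dihydro-1-benzofuran-3-yl]propan-2-one | COc1cc([C@@H]2Oc3ccc(Br)cc3[C@H]2CC(C)=O)cc(OC)c1OC
F10 | step 3 | [(2R,3S)-5-bromo-2-(3,4,5-trimethoxyphenyl)-2,3-dihydro-1-benzofuran-3-yl]methyl acetate | COc1cc([C@@H]2Oc3ccc(Br)cc3[C@H]2COC(C)=O)cc(OC)c1OC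
F11 | step 4 | 1-[(2R,3S)-5-bromo-2-(3,4,5-trimethoxyphenyl)-2,3-dihydro-1-benzofuran-3-yl]propane-1,2-diol (mixture at the diol carbons) | COc1cc([C@@H]2Oc3ccc(Br)cc3[C@H]2C(O)C(C)O)cc(OC)c1OC
A1 | alternative 1 | (2R,3S)-trans-3-[(tert-butyldimethylsilyloxy)methyl]-5-[(E)-3-(tert-butyldimethylsilyloxy)prop-1-en-1-yl]-7-(triisopropylsilyl)-2-(3,4,5-trimethoxyphenyl)-2,3-dihydro-1-benzofuran | COc1cc([C@@H]2Oc3c([Si](C(C)C)(C(C)C)C(C)C)cc(/C=C/CO[Si](C)(C)C(C)(C)C)cc3[C@H]2CO[Si](C)(C)C(C)(C)C)cc(OC)c1OC
A2 | alternative 1 | (1R,2S)-2-[(tert-butyldimethylsilyloxy)methyl]-1-(3,4,5-trimethoxyphenyl)but-3-yn-1-yl (triisopropylsilyl)ethynyl ether | COc1cc([C@H](OC#C[Si](C(C)C)(C(C)C)C(C)C)[C@@H](C#C)CO[Si](C)(C)C(C)(C)C)cc(OC)c1OC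
A3 | alternative 1 | (E)-tert-butyl(dimethyl)(pent-2-en-4-yn-1-yloxy)silane | C#C/C=C/CO[Si](C)(C)C(C)(C)C
A4 | alternative 2 | methyl 5-bromo-2-(3,4,5-trimethoxyphenyl)-1-benzofuran-3-carboxylate | COC(=O)c1c(-c2cc(OC)c(OC)c(OC)c2)oc2ccc(Br)cc12
A5 | alternative 2 | 4-bromo-2-[(3,4,5-trimethoxyphenyl)ethynyl]phenol | COc1cc(C#Cc2cc(Br)ccc2O)cc(OC)c1OC
A6 | alternative 3 | methyl (2R,3S)-trans-3-[(tert-butyldimethylsilyloxy)methyl]-2-(3,4,5-trimethoxyphenyl)-2,3-dihydro-1-benzofuran-5-carboxylate | COc1cc([C@@H]2Oc3ccc(C(=O)OC)cc3[C@H]2CO[Si](C)(C)C(C)(C)C)cc(OC)c1OC
A7 | alternative 3 | tert-butyl(dimethyl){[(2R,3S)-2-(3,4,5-trimethoxyphenyl)-5-vinyl-2,3-dihydrofuran-3-yl]methoxy}silane | COc1cc([C@@H]2OC(C=C)=C[C@H]2CO[Si](C)(C)C(C)(C)C)cc(OC)c1OC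
A8 | alternative 3 | methyl propiolate | C#CC(=O)OC
A9 | alternative 3 | (4S,5R)-4-[(tert-butyldimethylsilyloxy)methyl]-5-(3,4,5-trimethoxyphenyl)oxolan-2-one | COc1cc([C@@H]2OC(=O)C[C@H]2CO[Si](C)(C)C(C)(C)C)cc(OC)c1OC
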